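**Retrosynthetic overview**
1. C7=C8 is disconnected last: aldol condensation of the chlorinated hydroxycyclopentenone 11 (ring, chlorine, lower chain, C12 carbinol) with the Z-enal 15.
2. Key disconnection is the C12–O bond: enantioconvergent aerobic gamma-hydroxylation of racemic 2-chloro-4-octenylcyclopentenone 8 through its planar dienolate sets the only stereocentre.
3. 8 comes from 3-ethoxycyclopent-2-en-1-one by C2 chlorination, alpha'-alkylation with (Z)-1-bromooct-2-ene and reductive 1,3-carbonyl transposition.
4. 15 comes from methyl hex-5-enoate by Z-retentive cross-metathesis with cis-but-2-ene-1,4-diol, then oxidation.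
5. Ring order: the single carbocycle is bought as the cyclopentenone; no ring is formed in the route.

Assumption: numbers are given to starting materials, intermediates and products; reagents, catalysts and solvents are named where they are used.

**Step 1**
Reactants: 1 3-ethoxycyclopent-2-en-1-one
Product: 2 2-chloro-3-ethoxycyclopent-2-en-1-one
Conditions: NCS (1.05 equiv), CH2Cl2, 0 °C to rt
Reagents that add atoms: N-chlorosuccinimide, ClN1C(=O)CCC1=O
Why: Electrophilic alpha-chlorination of a vinylogous ester; C2 is the nucleophilic carbon of the enol ether and the product stays conjugated.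

**Step 2**
Reactants: 3 (Z)-oct-2-en-1-ol
Product: 4 (Z)-1-bromooct-2-ene
Conditions: CBr4, PPh3, CH2Cl2, −20 to 0 °C
Reagents that add atoms: carbon tetrabromide, BrC(Br)(Br)Br
Why: Appel bromination by SN2 displacement of the primary oxyphosphonium, cold enough to keep the Z olefin.

**Step 3**
Reactants: 2 2-chloro-3-ethoxycyclopent-2-en-1-one; 4 (Z)-1-bromooct-2-ene
Product: 6 rac-2-chloro-3-ethoxy-5-[(Z)-oct-2-en-1-yl]cyclopent-2-en-1-one, via lithium enolate 5 (not isolated)
Conditions: LiN(iPr)2, THF, −78 °C; then 4, DMPU, −78 to −20 °C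
Reagents that add atoms: none
Why: Stork–Danheiser kinetic alpha'-deprotonation of the vinylogous ester and SN2 C-alkylation by the primary allylic bromide; the new stereocentre is racemic and is erased in step 5.

**Step 4**
Reactants: 6 rac-2-chloro-3-ethoxy-5-[(Z)-oct-2-en-1-yl]cyclopent-2-en-1-one
Product: 8 rac-2-chloro-4-[(Z)-oct-2-en-1-yl]cyclopent-2-en-1-one, via allylic alcohol 7 (not isolated)
Conditions: iBu2AlH, toluene, −78 °C; then 1 M HCl, THF, 0 °C to rt
Reagents that add atoms: water, O
Why: 1,2-reduction followed by the acid-mediated Stork–Danheiser transposition (ionisation of the allylic alcohol to the alkoxyallyl cation, water attack at the ethoxy carbon, loss of ethanol) gives the transposed alpha-chloroenone; the alkyl-bearing carbon stays racemic.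

**Step 5**
Reactants: 8 rac-2-chloro-4-[(Z)-oct-2-en-1-yl]cyclopent-2-en-1-one
Product: 11 (S)-2-chloro-4-hydroxy-4-[(Z)-oct-2-en-1-yl]cyclopent-2-en-1-one, via caesium dienolate 9 (not isolated), via tertiary hydroperoxide 10 (not isolated)
Conditions: N-(9-anthracenylmethyl)cinchoninium or -cinchonidinium bromide (10 mol%; pseudoenantiomer chosen for the S configuration of 11), Cs2CO3, O2 (1 atm), P(OEt)3, toluene, −20 °C
Reagents that add atoms: dioxygen, O=O
Why: Proposed new method: enantioconvergent vinylogous aerobic hydroxylation under chiral phase-transfer catalysis; both enantiomers of 8 lose the acidic gamma C–H to give one planar, chlorine-stabilised extended dienolate that pairs with the chiral ammonium cation (its free hydroxyl hydrogen-bonded to the enolate oxygen, the anthracenyl wall covering one face), triplet O2 attacks the open face at the gamma carbon (largest distal coefficient, tertiary radical character; the alpha carbon is blocked by chlorine) to form the C12–O bond and the stereocentre, and P(OEt)3 reduces the hydroperoxide at once so it cannot epoxidise the enone; the closest known reactions are cinchona phase-transfer aerobic alpha-hydroxylation of 2-substituted cyclic ketones with O2 and P(OEt)3, and gamma-selective autoxidation of dienolates.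

**Step 6**
Reactants: 12 methyl hex-5-enoate; 13 (Z)-but-2-ene-1,4-diol
Product: 14 methyl (Z)-7-hydroxyhept-5-enoate
Conditions: Ru(=CH-C6H4-2-OiPr)(SIMes)(S2C6H2Cl2-3,6) (5 mol%), 13 (3 equiv), THF, 22 °C, 100 torr
Reagents that add atoms: none
Why: Stereoretentive olefin cross-metathesis with a ruthenium dithiolate carbene transfers the Z geometry of the diol to the new allylic alcohol.

**Step 7**
Reactants: 14 methyl (Z)-7-hydroxyhept-5-enoate
Product: 15 methyl (Z)-7-oxohept-5-enoate
Conditions: TEMPO (10 mol%), PhI(OAc)2, CH2Cl2, 0 °C to rt; used crude at once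
Reagents that add atoms: none
Why: Oxoammonium (TEMPO) oxidation of an allylic alcohol under near-neutral conditions gives the Z-enal without Z to E isomerisation.

**Step 8**
Reactants: 11 (S)-2-chloro-4-hydroxy-4-[(Z)-oct-2-en-1-yl]cyclopent-2-en-1-one; 15 methyl (Z)-7-oxohept-5-enoate
Product: 19 chlorovulone I, via dilithium alkoxide enolate 16 (not isolated), via dilithium aldolate 17 (not isolated), via secondary mesylate 18 (not isolated)
Conditions: LiN(iPr)2 (2.1 equiv), THF, −78 °C (11 added to the base); 15, −78 °C; MsCl (1.05 equiv), −78 °C; Et3N, −78 to 0 °C; aq NH4Cl; dim light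
Reagents that add atoms: none
Why: Directed aldol addition of the alpha'-enolate (the alkoxide cannot leave, and enolate formation blocks retro-aldol), selective mesylation of the less hindered secondary aldolate oxygen and E1cB elimination give the cross-conjugated dienone, with the 7E isomer (chain anti to the carbonyl) favoured and the minor 7Z isomer removed by chromatography; C12 is quaternary and untouched, and the 5Z and 14Z olefins are carried through.

**Compound list**
1 | 3-ethoxycyclopent-2-en-1-one | CCOC1=CC(=O)CC1 | starting material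
2 | 2-chloro-3-ethoxycyclopent-2-en-1-one | CCOC1=C(Cl)C(=O)CC1 | intermediate
3 | (Z)-oct-2-en-1-ol | CCCCC/C=C\CO | starting material
4 | (Z)-1-bromooct-2-ene | CCCCC/C=C\CBr | intermediate
5 | lithium 5-chloro-4-ethoxycyclopenta-1,4-dien-1-olate (lithium enolate of 2) | [Li+].[O-]C1=CCC(OCC)=C1Cl | intermediate
6 | rac-2-chloro-3-ethoxy-5-[(Z)-oct-2-en-1-yl]cyclopent-2-en-1-one | CCCCC/C=C\CC1CC(OCC)=C(Cl)C1=O | intermediate
7 | 2-chloro-3-ethoxy-5-[(Z)-oct-2-en-1-yl]cyclopent-2-en-1-ol (racemic, both diastereomers) | CCCCC/C=C\CC1CC(OCC)=C(Cl)C1O | intermediate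
8 | rac-2-chloro-4-[(Z)-oct-2-en-1-yl]cyclopent-2-en-1-one | CCCCC/C=C\CC1CC(=O)C(Cl)=C1 | intermediate
9 | caesium 2-chloro-4-[(Z)-oct-2-en-1-yl]cyclopenta-1,3-dien-1-olate (reacts as the ion pair with the chiral ammonium cation) | [Cs+].[O-]C1=C(Cl)C=C(C/C=C\CCCCC)C1 | intermediate
10 | (S)-2-chloro-4-hydroperoxy-4-[(Z)-oct-2-en-1-yl]cyclopent-2-en-1-one | CCCCC/C=C\C[C@@]1(OO)C=C(Cl)C(=O)C1 | intermediate
11 | (S)-2-chloro-4-hydroxy-4-[(Z)-oct-2-en-1-yl]cyclopent-2-en-1-one | CCCCC/C=C\C[C@@]1(O)C=C(Cl)C(=O)C1 | intermediate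
12 | methyl hex-5-enoate | C=CCCCC(=O)OC | starting material
13 | (Z)-but-2-ene-1,4-diol | OC/C=C\CO | starting material
14 | methyl (Z)-7-hydroxyhept-5-enoate | OC/C=C\CCCC(=O)OC | intermediate
15 | methyl (Z)-7-oxohept-5-enoate | O=C/C=C\CCCC(=O)OC | intermediate
16 | dilithium alkoxide enolate of 11 (configuration as in 11) | [Li+].[Li+].CCCCC/C=C\C[C@@]1([O-])C=C(Cl)C([O-])=C1 | intermediate
17 | dilithium aldolate of 11 and 15 (C7 and C8 epimers, C12 as in 11) | [Li+].[Li+].CCCCC/C=C\C[C@@]1([O-])C=C(Cl)C(=O)C1C([O-])/C=C\CCCC(=O)OC | intermediate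
18 | C7 mesylate of the aldol, as its C12 lithium alkoxide | [Li+].CCCCC/C=C\C[C@@]1([O-])C=C(Cl)C(=O)C1C(OS(C)(=O)=O)/C=C\CCCC(=O)OC | intermediate
19 | chlorovulone I, methyl (5Z,7E,14Z)-(12R)-10-chloro-12-hydroxy-9-oxoprosta-5,7,10,14-tetraen-1-oate | CCCCC/C=C\C[C@@]1(O)C=C(Cl)C(=O)/C1=C/C=C\CCCC(=O)OC | target

**Step count**
Total: 8 steps. Longest linear sequence: 5 steps (steps 1, 3, 4, 5, 8). Side branches: step 2 (one step) and steps 6–7 (two steps).

**Three steps most likely to fail**

Step 5 (the proposed new hydroxylation). Risks are oxygenation at the alpha' carbon, attack of hydroxide or hydroperoxide on the alpha-chloroenone, retro-aldol erosion of the carbinol, and low enantioselectivity; the sense of induction is not predictable and must be checked. The fallback uses known chemistry and sets out from 6. The kinetic alpha'-enolate, lithium 5-chloro-4-ethoxy-2-[(Z)-oct-2-en-1-yl]cyclopenta-1,4-dien-1-olate F1, is made with LiN(iPr)2 in THF at −78 °C. It is hydroxylated with enantiopure (camphorylsulfonyl)oxaziridine (Davis asymmetric enolate hydroxylation; the antipode of the reagent is chosen by the rotation of the product) to give (S)-2-chloro-3-ethoxy-5-hydroxy-5-[(Z)-oct-2-en-1-yl]cyclopent-2-en-1-one F2. Reduction with iBu2AlH gives (1S)-3-chloro-4-ethoxy-1-[(Z)-oct-2-en-1-yl]cyclopent-3-ene-1,2-diol F3, and work-up with 1 M HCl carries out the same transposition as in step 4. The fallback comes back to the route at 11.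

Step 8 (one-pot aldol condensation of the unprotected hydroxy ketone). Risks are retro-aldol of the lithium alkoxide before enolisation, mesylation of the tertiary alkoxide, scrambling of the Z-allylic mesylate and a poor 7E:7Z ratio. The fallback sets out from 11 and follows the protected, stepwise sequence. TMSCl and imidazole in DMF give (S)-2-chloro-4-[(Z)-oct-2-en-1-yl]-4-(trimethylsilyloxy)cyclopent-2-en-1-one F4. LiN(iPr)2 in THF at −78 °C gives its lithium enolate F5, which adds to 15 to give the isolated silyl-protected aldol F6. MsCl and Et3N in CH2Cl2 give the silyl-protected secondary mesylate F7, which eliminates with DBU to the O-trimethylsilyl ether of chlorovulone I F8. HF·pyridine in MeCN at 0 °C removes the silyl group, and the fallback comes back to the route at 19.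

Step 3 (alkylation of the cyclopentenone vinylogous ester enolate). Risks are sluggish alkylation, dialkylation, and SN2' or Z to E leakage of the allylic bromide. The fallback sets out from 2. The same enolate 5 is alkylated with commercial 1-bromooct-2-yne (more reactive, no olefin geometry at stake) to give 2-chloro-3-ethoxy-5-(oct-2-yn-1-yl)cyclopent-2-en-1-one F9. Semi-hydrogenation (H2, Pd/CaCO3 poisoned with Pb(OAc)2, quinoline, EtOAc) then sets the Z olefin. The fallback comes back to the route at 6 and makes step 2 unnecessary.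

**Further compounds**
F1 | step 5 | lithium 5-chloro-4-ethoxy-2-[(Z)-oct-2-en-1-yl]cyclopenta-1,4-dien-1-olate | [Li+].[O-]C1=C(C/C=C\CCCCC)CC(OCC)=C1Cl
F2 | step 5 | (S)-2-chloro-3-ethoxy-5-hydroxy-5-[(Z)-oct-2-en-1-yl]cyclopent-2-en-1-one | CCCCC/C=C\C[C@@]1(O)C(=O)C(Cl)=C(OCC)C1
F3 | step 5 | (1S)-3-chloro-4-ethoxy-1-[(Z)-oct-2-en-1-yl]cyclopent-3-ene-1,2-diol (both C2 epimers) | CCCCC/C=C\C[C@@]1(O)C(O)C(Cl)=C(OCC)C1
F4 | step 8 | (S)-2-chloro-4-[(Z)-oct-2-en-1-yl]-4-(trimethylsilyloxy)cyclopent-2-en-1-one | CCCCC/C=C\C[C@@]1(O[Si](C)(C)C)C=C(Cl)C(=O)C1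
F5 | step 8 | lithium enolate of F4 | [Li+].CCCCC/C=C\C[C@@]1(O[Si](C)(C)C)C=C(Cl)C([O-])=C1
F6 | step 8 | silyl-protected aldol of F4 and 15 (C7 and C8 epimers) | CCCCC/C=C\C[C@@]1(O[Si](C)(C)C)C=C(Cl)C(=O)C1C(O)/C=C\CCCC(=O)OC
F7 | step 8 | silyl-protected secondary mesylate | CCCCC/C=C\C[C@@]1(O[Si](C)(C)C)C=C(Cl)C(=O)C1C(OS(C)(=O)=O)/C=C\CCCC(=O)OC
F8 | step 8 | O-trimethylsilyl ether of chlorovulone I | CCCCC/C=C\C[C@@]1(O[Si](C)(C)C)C=C(Cl)C(=O)/C1=C/C=C\CCCC(=O)OC
F9 | step 3 | 2-chloro-3-ethoxy-5-(oct-2-yn-1-yl)cyclopent-2-en-1-one (racemic) | CCCCCC#CCC1CC(OCC)=C(Cl)C1=O
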